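## Analysis of the target

Atoms are numbered as in the halimane skeleton: C1–C10 form the decalin, C11–C15 the side chain (C15 carries the acetate), C16 is the C13 methyl, C17 the C8 methyl, C18 the ester carbon, C19 the C4 methyl and C20 the C9 methyl. Target 32 is an octalin: ring A (C1–C5, C10) holds the trisubstituted C1=C10 alkene and ring B (C5–C10) is saturated. There are four stereocentres: quaternary C4 (CO2Me, CH3), C5 (H), C8 (CH3) and quaternary C9 (CH3, side chain). H5, the C4 ester and the C9 side chain lie on one face; the C4, C8 and C9 methyl groups lie on the other. The sensitive groups are the ionisable, base-labile allylic acetate, the E-configured C13=C14 alkene and the C1=C10 alkene, which acid could move to the tetrasubstituted C5=C10 position. The difficulty lies in two quaternary carbons, one of them (C9) flanked by the C8 stereocentre and by sp2 C10, and in relating C4/C5 to C8/C9 across the ring fusion. The strategy rests on the C5–C10 fusion bond. Cutting it opens both rings to a cyclodecane in which C9=C10 is an enolate and C5=C6 an alkene. C8 and C9 can be set while that ring is made, and the two π systems can then be joined again across the ring.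

## Retrosynthetic reasoning

**32 ⇒ 30.** The acetate is put on last, from alcohol 31, because it would not survive organometallic or hydride bases. Alcohol 31 comes from silyl ether 30. The silyl ether is the only protecting group of the route and is inert to every earlier step.

**30 ⇒ 28.** The C1=C10 alkene is traced to tertiary C10 alcohol 29 by a syn elimination. In the trans-fused decalinol C9 is quaternary and H5 is anti to the hydroxyl, so only C1 offers a cis hydrogen. Alcohol 29 comes from homoallylic alcohol 28 by saturating the C6=C7 alkene, which is the one unwanted mark left by the ring-forming step. That alkene is cis-disubstituted, so it can be told apart from the trisubstituted side-chain alkene.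

**28 ⇒ 24 (key disconnection).** Three bonds are cut: C5–C10 (transannular carbonyl-ene), C9–C20 (enolate methylation) and C7–C8 (oxy-Cope). This leads through ketone 27 and enolate 26 to trans-1,2-dialkenylcyclohexanol 24, whose C5–C10 bond is the one broken in the forward [3,3] shift. The cut is made here because it removes both rings and the C5, C8, C9 and C10 stereocentres at once and leaves a monocyclic precursor with only three stereocentres. Forward, the step has to pass the Z geometry of the alkenyl group to C8 through a chair, methylate C9 on the outer face of the macrocyclic enolate, and re-close C5–C10 on the original faces.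

**24 ⇒ 14 + 21.** The C9–C10 bond is cut to ketone 14 and the alkenyl metal derived from Z-bromoalkene 21. The equatorial vinyl group at C5 and the axial C19 methyl of 14 direct the nucleophile to the face trans to the vinyl group, so C10 needs no separate control. The Z geometry of 21 is carried into 24 unchanged.

**14 ⇒ 4 + 5 + 3.** The C4–C18 and C5–C6 bonds are cut in a vicinal difunctionalisation of enone 4. The carboxyl group enters as the 2-methylprop-1-enyl group of bromide 5 by a catalytic enantioselective conjugate addition, which sets C4. The enolate formed only at C5 is trapped by aldehyde 3 (made from 1 and 2) as a latent vinyl group, trans to the alkenyl group. The alkenyl surrogate is then cut down to the ester through 10, 11, 12 and 13. The surrogate must be the nucleophile and the vinyl equivalent the electrophile, because only this order gives the vinyl group trans to the future ester. A trisubstituted surrogate is chosen so that a peracid can tell it from the vinyl group.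

**21 ⇒ 19 + 16; 19 ⇒ 17; 16 ⇒ 15.** The C9–C11 bond is cut to the borane from diene 19 and dibromoalkene 16. Coupling at the bromine trans to the methyl group leaves the bromine cis to C17, which is the required Z geometry. Diene 19 comes from enynol 17, which supplies the E-configured C13=C14 alkene ready-made. Dibromoalkene 16 comes from aldehyde 15.

## Alternatives that were turned down

**Alternative 1:** The C3–C4 bond is cut. The precursor is a δ-lactone fused to a finished ring B, with oxygen linking C1 to the acyl carbon on C4 and a vinyl group (C2=C3) on C1. Forward, the silyl ketene acetal of this lactone (amide base, chlorosilane) undergoes a [3,3] shift that forms C3–C4, breaks C1–O and closes ring A to give acid A1. In its favour, C4 is set by a ring-constrained, substrate-controlled pericyclic step and the carboxyl group arrives at the right oxidation level. On control of C4 this is stronger than the chosen route, which relies on a catalyst. Against it, the alkene arrives at C1=C2 and must be moved to C1=C10 in competition with the tetrasubstituted C5=C10 position. The lactone also needs ring B with C5, C8, quaternary C9, C10 and C1 already in place, so the stereochemical work is done in a long linear sequence before the key step. The butynyl chain of A1 still has to be taken to the E-trisubstituted allylic acetate. The chosen strategy instead creates C5, C8 and C9 in one step from flat precursors and carries the complete side chain from the start.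

**Alternative 2:** The C2–C3 and C4–C5 bonds are cut. The partners are a semicyclic diene (C5=C10 in ring B, C1=C2 as a vinyl group on C10) that already carries C8 and C9, and methacrolein A2 as the C3=C4 unit. Forward, a chiral oxazaborolidinium Lewis acid promotes an exo [4+2] addition that closes ring A and gives aldehyde A3 with the alkene directly at C1=C10. In its favour, the alkene position is fixed by the mechanism, two bonds and two stereocentres form together, the route is convergent, and aldehyde to methyl ester is routine. On the alkene this is stronger than the chosen route, which spends a hydrogenation and a dehydration on it. Against it, C4–C5 must form between a fully substituted dienophile carbon and the ring terminus of a diene whose neighbouring C10 bears quaternary C9. The directing effects of the C5 and C10 substituents on regiochemistry oppose each other. The two diene faces differ only by methyl versus chain at C9, so the catalyst would have to override the substrate. The diene itself needs the vicinal C8/C9 pair made beforehand by separate asymmetric chemistry, and A3 again ends in an alkyne. The chosen strategy obtains C8 and C9 from alkene geometry and a chair transition state.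

**Alternative 3:** The C9–C10 bond is cut. The precursor is a ring A enol triflate at C10 with a chain from C5 that ends in a C9=C11 alkene. Forward, zerovalent palladium with a phosphine inserts into the C10 triflate and adds 6-exo to C9=C11. This forms quaternary C9 and ring B, and β-hydride loss leaves a vinyl group, giving ester A4. In its favour, this is a dependable catalytic way to make a quaternary carbon next to an sp2 carbon, the C1=C10 alkene never has to be moved, and β-hydride loss has only one direction. On C9 and on the alkene position it is at least as strong as the chosen route. Against it, the C9 configuration depends on 1,2-induction from C8 in the cyclisation. C4, C5 and C8, including the remote C5/C8 pair, must be set independently in the open-chain precursor. A4 carries only two side-chain carbons, so C13–C16 and the E alkene must be added after the key step, in the presence of C1=C10. The chosen strategy sets C5, C8 and C9 together from a precursor with three stereocentres and needs no chain extension afterwards.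

Key step: step 13

Remarks: the antipode of the chiral ligand in step 2 is the one that gives the 3R adduct. Enynol 17 is taken as the commercial, geometrically pure E isomer.

## Route

**Step 1**
Reactants: 1 benzeneselenenyl chloride; 2 ethoxyethene
Product: 3 2-(phenylselanyl)acetaldehyde
Conditions: CH2Cl2, −78 °C to rt; then H2O, NaHCO3
Reagents that add atoms: water, O
Why: Electrophilic selenenylation of the enol ether puts selenium on the terminal carbon; hydrolysis of the resulting α-chloro ether should give the aldehyde, which is used fresh.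

**Step 2**
Reactants: 4 3-methylcyclohex-2-en-1-one; 5 1-bromo-2-methylprop-1-ene; 3 2-(phenylselanyl)acetaldehyde
Product: 9 (2S,3R)-2-[1-hydroxy-2-(phenylselanyl)ethyl]-3-methyl-3-(2-methylprop-1-en-1-yl)cyclohexan-1-one, via (2-methylprop-1-en-1-yl)lithium 6 (not isolated), via dimethyl(2-methylprop-1-en-1-yl)alane 7 (not isolated), via dimethylaluminium enolate 8 (not isolated)
Conditions: 5, t-BuLi, Et2O, −78 °C; Me2AlCl, −78 to 0 °C; 4, copper thiophene-2-carboxylate Cu(C5H3O2S) (10 mol%), Ph2P–N[CH(CH3)(2-naphthyl)]2 (11 mol%), Et2O, −30 °C; then 3, −78 °C; aq. KNaC4H4O6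
Reagents that add atoms: none
Why: Copper-catalysed enantioselective conjugate addition of an alkenylalane to a β-methyl cyclic enone should set quaternary C4 under ligand control and give the enolate only at C5. Aldol capture by 3 should occur anti to the pseudo-axial alkenyl group, placing the new C5 substituent trans to it; the carbinol centre is lost in step 3.

**Step 3**
Reactants: 9 (2S,3R)-2-[1-hydroxy-2-(phenylselanyl)ethyl]-3-methyl-3-(2-methylprop-1-en-1-yl)cyclohexan-1-one
Product: 10 (2R,3R)-2-ethenyl-3-methyl-3-(2-methylprop-1-en-1-yl)cyclohexan-1-one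
Conditions: MsCl, Et3N, CH2Cl2, 0 °C
Reagents that add atoms: none
Why: Mesylation and selenium-assisted anti elimination of the β-hydroxy selenide should place the alkene between the carbinol carbon and the selenium-bearing carbon. The vinyl group forms out of conjugation, and the short, cold exposure to base should leave C5 intact.

**Step 4**
Reactants: 10 (2R,3R)-2-ethenyl-3-methyl-3-(2-methylprop-1-en-1-yl)cyclohexan-1-one
Product: 11 (2R,3S)-3-(3,3-dimethyloxiran-2-yl)-2-ethenyl-3-methylcyclohexan-1-one
Conditions: mCPBA, NaHCO3, CH2Cl2, 0 °C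
Reagents that add atoms: 3-chloroperoxybenzoic acid, OOC(=O)c1cccc(Cl)c1
Why: Peracid epoxidation is far faster at the trisubstituted alkene than at the monosubstituted vinyl group, and Baeyer–Villiger oxidation of the ketone should be slow under buffered, cold conditions.

**Step 5**
Reactants: 11 (2R,3S)-3-(3,3-dimethyloxiran-2-yl)-2-ethenyl-3-methylcyclohexan-1-one
Product: 12 (1S,2R)-2-ethenyl-1-methyl-3-oxocyclohexane-1-carbaldehyde
Conditions: H5IO6, THF/H2O, 0 °C to rt
Reagents that add atoms: none
Why: Hydrolytic opening of the epoxide and glycol cleavage in one pot should release acetone and a non-enolisable neopentyl aldehyde at C18.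

**Step 6**
Reactants: 12 (1S,2R)-2-ethenyl-1-methyl-3-oxocyclohexane-1-carbaldehyde
Product: 13 (1S,2R)-2-ethenyl-1-methyl-3-oxocyclohexane-1-carboxylic acid
Conditions: NaClO2, NaH2PO4, 2-methylbut-2-ene, t-BuOH/H2O, rt
Reagents that add atoms: sodium chlorite, [Na+].[O-]Cl=O
Why: Pinnick oxidation is selective for the aldehyde; the alkene scavenger removes hypochlorous acid before it can attack the vinyl group, and the weakly acidic medium should not epimerise C5.

**Step 7**
Reactants: 13 (1S,2R)-2-ethenyl-1-methyl-3-oxocyclohexane-1-carboxylic acid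
Product: 14 methyl (1S,2R)-2-ethenyl-1-methyl-3-oxocyclohexane-1-carboxylate
Conditions: Me3SiCHN2, PhMe/MeOH, 0 °C
Reagents that add atoms: (trimethylsilyl)diazomethane, C[Si](C)(C)C=[N+]=[N-]
Why: Esterification by O-alkylation of the carboxylic acid avoids attack at the hindered neopentyl carboxyl carbon and needs neither acid nor base, so the β,γ-unsaturated ketone should stay unconjugated.

**Step 8**
Reactants: 15 acetaldehyde
Product: 16 1,1-dibromoprop-1-ene
Conditions: CBr4, PPh3, Zn, CH2Cl2, rt; then 15, 0 °C
Reagents that add atoms: tetrabromomethane, BrC(Br)(Br)Br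
Why: Ramirez dibromo-olefination (first stage of the Corey–Fuchs sequence) of an unhindered aldehyde; the volatile product is distilled.

**Step 9**
Reactants: 17 (2E)-3-methylpent-2-en-4-yn-1-ol
Product: 18 tert-butyldimethyl{[(2E)-3-methylpent-2-en-4-yn-1-yl]oxy}silane
Conditions: TBSCl, imidazole, DMF, rt
Reagents that add atoms: tert-butyl(chloro)dimethylsilane, CC(C)(C)[Si](C)(C)Cl
Why: Standard silylation of a primary allylic alcohol; the ether must survive t-BuLi, KH and fluoride-free steps up to step 16.

**Step 10**
Reactants: 18 tert-butyldimethyl{[(2E)-3-methylpent-2-en-4-yn-1-yl]oxy}silane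
Product: 19 tert-butyldimethyl{[(2E)-3-methylpenta-2,4-dien-1-yl]oxy}silane
Conditions: H2 (1 atm), Pd/CaCO3 poisoned with Pb(OAc)2, quinoline, hexane, rt
Reagents that add atoms: none
Why: Lindlar semi-hydrogenation of the terminal alkyne should stop at the vinyl group and leave the E alkene untouched.

**Step 11**
Reactants: 19 tert-butyldimethyl{[(2E)-3-methylpenta-2,4-dien-1-yl]oxy}silane; 16 1,1-dibromoprop-1-ene
Product: 21 {[(2E,6Z)-6-bromo-3-methylocta-2,6-dien-1-yl]oxy}(tert-butyl)dimethylsilane, via B-alkyl-9-borabicyclo[3.3.1]nonane 20 (not isolated)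
Conditions: 9-BBN, THF, 0 °C to rt; then 16, PdCl2(dppf) (5 mol%), AsPh3, Cs2CO3, DMF/H2O, rt
Reagents that add atoms: none
Why: 9-BBN should add to the terminal CH2 of the monosubstituted alkene only. In the B-alkyl Suzuki–Miyaura coupling, oxidative addition occurs at the C–Br bond trans to the methyl group (the less hindered one), so the alkyl group ends trans to C17 and the remaining bromine cis to it, which is the Z isomer.

**Step 12**
Reactants: 21 {[(2E,6Z)-6-bromo-3-methylocta-2,6-dien-1-yl]oxy}(tert-butyl)dimethylsilane; 14 methyl (1S,2R)-2-ethenyl-1-methyl-3-oxocyclohexane-1-carboxylate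
Product: 24 methyl (1S,2R,3S)-3-{(2Z,6E)-8-[(tert-butyldimethylsilyl)oxy]-6-methylocta-2,6-dien-3-yl}-2-ethenyl-3-hydroxy-1-methylcyclohexane-1-carboxylate, via alkenyllithium 22 (not isolated), via alkenylcerium dichloride 23 (not isolated)
Conditions: 21, t-BuLi (2 equiv), Et2O, −78 °C; CeCl3, THF, −78 °C; then 14, −78 to −40 °C; aq. NH4Cl
Reagents that add atoms: none
Why: Bromine–lithium exchange keeps the alkene geometry; the organocerium reagent is nucleophilic but weakly basic, so it should add to the hindered, enolisable ketone without deprotonating C5 or attacking the neopentyl ester. Attack is equatorial, trans to the equatorial C5 vinyl group, because the axial face is blocked by the axial C19 methyl; this sets C10 with the two alkenyl groups trans.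

**Step 13**
Reactants: 24 methyl (1S,2R,3S)-3-{(2Z,6E)-8-[(tert-butyldimethylsilyl)oxy]-6-methylocta-2,6-dien-3-yl}-2-ethenyl-3-hydroxy-1-methylcyclohexane-1-carboxylate
Product: 28 methyl (1S,4aS,5S,6R,8aR)-5-{(3E)-5-[(tert-butyldimethylsilyl)oxy]-3-methylpent-3-en-1-yl}-4a-hydroxy-1,5,6-trimethyl-1,2,3,4,4a,5,6,8a-octahydronaphthalene-1-carboxylate, via potassium alkoxide 25 (not isolated), via ten-membered potassium enolate 26 (not isolated), via C9-methylated cyclodecenone 27 (not isolated)
Conditions: KH, 18-crown-6, THF, 0 to 40 °C; MeI, −78 to 0 °C; aq. NH4Cl, extraction; crude 27 in PhMe, 150 °C (sealed tube)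
Reagents that add atoms: iodomethane, CI
Why: The step joins an anionic oxy-Cope rearrangement, an enolate C-methylation and a transannular carbonyl-ene reaction, each known for 1,2-dialkenylcyclohexanols and (E)-cyclodec-5-enones; running them in sequence without isolation is the untested part. Alkoxide 25 rearranges through a chair in which the two equatorial alkenyl groups are gauche: C7–C8 forms, C5–C10 breaks, and the Z methyl group C17 sits axial, which fixes C8 and gives enolate 26 with both ring alkenes trans in the ring. The tetrasubstituted enolate cannot turn through the ring, so iodomethane should reach C9 only from the outer face, anti to the C5=C6 unit, placing C20 cis to C17. On heating, ketone 27 closes in a six-centre ene process: C5 adds to C10 from the inner face while the C7 hydrogen on that face passes to oxygen and the alkene moves to C6=C7. The single C5–C10 bond closes ring A in a 6-exo sense with respect to the alkene (only C5 enters it) and ring B in a 6-endo sense (C5, C6 and C7 lie in it). Because the alkene is E and the ene step is suprafacial, H5 ends on the face opposite the C10–O bond, so the fusion is trans; the sense at C5 and C10 follows from re-closure on the faces that were bonded in 24. The step needs chair over boat in the [3,3] shift, C- over O-methylation, and closure before the C5=C6 unit turns through the ring; the trans-diequatorial alkenyl groups, the soft iodide electrophile at low temperature and the quaternary C4 next to the alkene are relied on for these. Quaternary C4 also leaves C7 as the only allylic hydrogen donor.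

**Step 14**
Reactants: 28 methyl (1S,4aS,5S,6R,8aR)-5-{(3E)-5-[(tert-butyldimethylsilyl)oxy]-3-methylpent-3-en-1-yl}-4a-hydroxy-1,5,6-trimethyl-1,2,3,4,4a,5,6,8a-octahydronaphthalene-1-carboxylate
Product: 29 methyl (1S,4aS,5S,6R,8aR)-5-{(3E)-5-[(tert-butyldimethylsilyl)oxy]-3-methylpent-3-en-1-yl}-4a-hydroxy-1,5,6-trimethyldecahydronaphthalene-1-carboxylate
Conditions: H2 (1 atm), RhCl(PPh3)3 (10 mol%), PhMe/EtOH, rt
Reagents that add atoms: none
Why: Homogeneous hydrogenation with RhCl(PPh3)3 reduces cis-disubstituted alkenes and is very slow on trisubstituted ones, so C6=C7 should be saturated and C13=C14 kept; no stereocentre is formed.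

**Step 15**
Reactants: 29 methyl (1S,4aS,5S,6R,8aR)-5-{(3E)-5-[(tert-butyldimethylsilyl)oxy]-3-methylpent-3-en-1-yl}-4a-hydroxy-1,5,6-trimethyldecahydronaphthalene-1-carboxylate
Product: 30 methyl (1S,5S,6R,8aS)-5-{(3E)-5-[(tert-butyldimethylsilyl)oxy]-3-methylpent-3-en-1-yl}-1,5,6-trimethyl-1,2,3,5,6,7,8,8a-octahydronaphthalene-1-carboxylate
Conditions: methyl N-(triethylammoniosulfonyl)carbamate (Burgess reagent), PhMe, 60 °C
Reagents that add atoms: none
Why: Burgess dehydration proceeds by syn elimination from the sulfamate ester. C9 is quaternary and H5 is anti to the axial oxygen, so only the cis hydrogen at C1 can be removed, which should give the C1=C10 alkene and not the C5=C10 isomer.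

**Step 16**
Reactants: 30 methyl (1S,5S,6R,8aS)-5-{(3E)-5-[(tert-butyldimethylsilyl)oxy]-3-methylpent-3-en-1-yl}-1,5,6-trimethyl-1,2,3,5,6,7,8,8a-octahydronaphthalene-1-carboxylate
Product: 31 methyl (1S,5S,6R,8aS)-5-[(3E)-5-hydroxy-3-methylpent-3-en-1-yl]-1,5,6-trimethyl-1,2,3,5,6,7,8,8a-octahydronaphthalene-1-carboxylate
Conditions: Bu4NF, THF, 0 °C to rt
Reagents that add atoms: none
Why: Fluoride cleavage of the primary silyl ether; the hindered methyl ester and both alkenes should be inert.

**Step 17**
Reactants: 31 methyl (1S,5S,6R,8aS)-5-[(3E)-5-hydroxy-3-methylpent-3-en-1-yl]-1,5,6-trimethyl-1,2,3,5,6,7,8,8a-octahydronaphthalene-1-carboxylate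
Product: 32 methyl (1S,5S,6R,8aS)-5-[(3E)-5-(acetyloxy)-3-methylpent-3-en-1-yl]-1,5,6-trimethyl-1,2,3,5,6,7,8,8a-octahydronaphthalene-1-carboxylate
Conditions: Ac2O, pyridine, DMAP (cat.), CH2Cl2, rt
Reagents that add atoms: acetic anhydride, CC(=O)OC(C)=O
Why: Acylation of the primary allylic alcohol under basic, non-ionising conditions should give the target without allylic transposition.

## Compound list

1 | benzeneselenenyl chloride | Cl[Se]c1ccccc1 | starting material
2 | ethoxyethene | CCOC=C | starting material
3 | 2-(phenylselanyl)acetaldehyde | O=CC[Se]c1ccccc1 | intermediate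
4 | 3-methylcyclohex-2-en-1-one | CC1=CC(=O)CCC1 | starting material
5 | 1-bromo-2-methylprop-1-ene | CC(C)=CBr | starting material
6 | (2-methylprop-1-en-1-yl)lithium | [Li]C=C(C)C | intermediate
7 | dimethyl(2-methylprop-1-en-1-yl)alane | C[Al](C)C=C(C)C | intermediate
8 | dimethylaluminium (3R)-3-methyl-3-(2-methylprop-1-en-1-yl)cyclohex-1-en-1-olate | CC(C)=C[C@@]1(C)CCCC(O[Al](C)C)=C1 | intermediate
9 | (2S,3R)-2-[1-hydroxy-2-(phenylselanyl)ethyl]-3-methyl-3-(2-methylprop-1-en-1-yl)cyclohexan-1-one (both carbinol epimers) | CC(C)=C[C@@]1(C)CCCC(=O)[C@@H]1C(O)C[Se]c1ccccc1 | intermediate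
10 | (2R,3R)-2-ethenyl-3-methyl-3-(2-methylprop-1-en-1-yl)cyclohexan-1-one | CC(C)=C[C@@]1(C)CCCC(=O)[C@@H]1C=C | intermediate
11 | (2R,3S)-3-(3,3-dimethyloxiran-2-yl)-2-ethenyl-3-methylcyclohexan-1-one (both epoxide epimers) | CC1(C)OC1[C@@]2(C)CCCC(=O)[C@@H]2C=C | intermediate
12 | (1S,2R)-2-ethenyl-1-methyl-3-oxocyclohexane-1-carbaldehyde | O=C[C@@]1(C)CCCC(=O)[C@@H]1C=C | intermediate
13 | (1S,2R)-2-ethenyl-1-methyl-3-oxocyclohexane-1-carboxylic acid | OC(=O)[C@@]1(C)CCCC(=O)[C@@H]1C=C | intermediate
14 | methyl (1S,2R)-2-ethenyl-1-methyl-3-oxocyclohexane-1-carboxylate | COC(=O)[C@@]1(C)CCCC(=O)[C@@H]1C=C | intermediate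
15 | acetaldehyde | CC=O | starting material
16 | 1,1-dibromoprop-1-ene | CC=C(Br)Br | intermediate
17 | (2E)-3-methylpent-2-en-4-yn-1-ol | C#C/C(C)=C/CO | starting material
18 | tert-butyldimethyl{[(2E)-3-methylpent-2-en-4-yn-1-yl]oxy}silane | C#C/C(C)=C/CO[Si](C)(C)C(C)(C)C | intermediate
19 | tert-butyldimethyl{[(2E)-3-methylpenta-2,4-dien-1-yl]oxy}silane | C=C/C(C)=C/CO[Si](C)(C)C(C)(C)C | intermediate
20 | 9-{(3E)-5-[(tert-butyldimethylsilyl)oxy]-3-methylpent-3-en-1-yl}-9-borabicyclo[3.3.1]nonane | CC(C)(C)[Si](C)(C)OC/C=C(C)/CCB1C2CCCC1CCC2 | intermediate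
21 | {[(2E,6Z)-6-bromo-3-methylocta-2,6-dien-1-yl]oxy}(tert-butyl)dimethylsilane | Br/C(CC/C(C)=C/CO[Si](C)(C)C(C)(C)C)=C\C | intermediate
22 | {(2E,6E)-8-[(tert-butyldimethylsilyl)oxy]-6-methylocta-2,6-dien-3-yl}lithium (lithium cis to the C17 methyl) | [Li]/C(CC/C(C)=C/CO[Si](C)(C)C(C)(C)C)=C\C | intermediate
23 | dichloro{(2Z,6E)-8-[(tert-butyldimethylsilyl)oxy]-6-methylocta-2,6-dien-3-yl}cerium | Cl[Ce](Cl)/C(CC/C(C)=C/CO[Si](C)(C)C(C)(C)C)=C\C | intermediate
24 | methyl (1S,2R,3S)-3-{(2Z,6E)-8-[(tert-butyldimethylsilyl)oxy]-6-methylocta-2,6-dien-3-yl}-2-ethenyl-3-hydroxy-1-methylcyclohexane-1-carboxylate | COC(=O)[C@@]1(C)CCC[C@@](O)(/C(CC/C(C)=C/CO[Si](C)(C)C(C)(C)C)=C\C)[C@@H]1C=C | intermediate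
25 | potassium C10 alkoxide of 24 | COC(=O)[C@@]1(C)CCC[C@@]([O-])(/C(CC/C(C)=C/CO[Si](C)(C)C(C)(C)C)=C\C)[C@@H]1C=C.[K+] | intermediate
26 | potassium (1S,2E,5R,6Z)-6-{(3E)-5-[(tert-butyldimethylsilyl)oxy]-3-methylpent-3-en-1-yl}-1-(methoxycarbonyl)-1,5-dimethylcyclodeca-2,6-dien-7-olate | COC(=O)[C@@]1(C)CCC/C([O-])=C(CC/C(C)=C/CO[Si](C)(C)C(C)(C)C)/[C@H](C)C/C=C/1.[K+] | intermediate
27 | methyl (1S,2E,5R,6S)-6-{(3E)-5-[(tert-butyldimethylsilyl)oxy]-3-methylpent-3-en-1-yl}-1,5,6-trimethyl-7-oxocyclodec-2-ene-1-carboxylate | COC(=O)[C@@]1(C)CCCC(=O)[C@@](C)(CC/C(C)=C/CO[Si](C)(C)C(C)(C)C)[C@H](C)C/C=C/1 | intermediate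
28 | methyl (1S,4aS,5S,6R,8aR)-5-{(3E)-5-[(tert-butyldimethylsilyl)oxy]-3-methylpent-3-en-1-yl}-4a-hydroxy-1,5,6-trimethyl-1,2,3,4,4a,5,6,8a-octahydronaphthalene-1-carboxylate | COC(=O)[C@@]1(C)CCC[C@]2(O)[C@@H]1C=C[C@@H](C)[C@]2(C)CC/C(C)=C/CO[Si](C)(C)C(C)(C)C | intermediate
29 | methyl (1S,4aS,5S,6R,8aR)-5-{(3E)-5-[(tert-butyldimethylsilyl)oxy]-3-methylpent-3-en-1-yl}-4a-hydroxy-1,5,6-trimethyldecahydronaphthalene-1-carboxylate | COC(=O)[C@@]1(C)CCC[C@]2(O)[C@@H]1CC[C@@H](C)[C@]2(C)CC/C(C)=C/CO[Si](C)(C)C(C)(C)C | intermediate
30 | methyl (1S,5S,6R,8aS)-5-{(3E)-5-[(tert-butyldimethylsilyl)oxy]-3-methylpent-3-en-1-yl}-1,5,6-trimethyl-1,2,3,5,6,7,8,8a-octahydronaphthalene-1-carboxylate | COC(=O)[C@@]1(C)CCC=C2[C@@H]1CC[C@@H](C)[C@]2(C)CC/C(C)=C/CO[Si](C)(C)C(C)(C)C | intermediate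
31 | methyl (1S,5S,6R,8aS)-5-[(3E)-5-hydroxy-3-methylpent-3-en-1-yl]-1,5,6-trimethyl-1,2,3,5,6,7,8,8a-octahydronaphthalene-1-carboxylate | COC(=O)[C@@]1(C)CCC=C2[C@@H]1CC[C@@H](C)[C@]2(C)CC/C(C)=C/CO | intermediate
32 | methyl (1S,5S,6R,8aS)-5-[(3E)-5-(acetyloxy)-3-methylpent-3-en-1-yl]-1,5,6-trimethyl-1,2,3,5,6,7,8,8a-octahydronaphthalene-1-carboxylate | COC(=O)[C@@]1(C)CCC=C2[C@@H]1CC[C@@H](C)[C@]2(C)CC/C(C)=C/COC(C)=O | target

## Step count and least certain steps

Total: 17 steps. Longest linear sequence: 13 steps (steps 1–7, then 12–17); counted from enone 4 it is 12.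

**Step 13 (key step).** The most likely failure is loss of facial control in the transannular closure. At the temperature of the thermal ene step the C5=C6 unit may turn through the ten-membered ring, so that C10 adds to the other face of C5. O-methylation of the crown-ether-separated potassium enolate is the second concern. The allylic strain between the Z methyl group and the alkoxide may also slow the [3,3] shift and favour fragmentation. Fallback: the sequence is run stepwise from 24 with isolated intermediates and a Lewis-acid closure. After the rearrangement (KH, 18-crown-6) the enolate is O-silylated with Me3SiCl to give the trimethylsilyl enol ether of the ten-membered ring F1. MeLi releases the lithium enolate F2, which is C-methylated with MeI to ketone 27, now isolated. Me2AlCl in CH2Cl2 at −78 °C then promotes the carbonyl-ene closure, below the temperature at which the ring equilibrates, and the route is rejoined at 28.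

**Step 2.** The hindered aluminium enolate may be captured poorly by aldehyde 3 (proton transfer or reversal of the aldol), or with low selectivity at C5. Fallback: from 4 and 5 the same conjugate addition is run and the enolate is trapped with Me3SiOSO2CF3 to give the trimethylsilyl enol ether F3. A Mukaiyama-type alkylation with bromoacetaldehyde diethyl acetal and TiCl4 gives the 2-(2-bromo-1-ethoxyethyl) ketone F4. Boord elimination with Zn in EtOH then forms the vinyl group and rejoins the route at 10.

**Step 11.** The monocoupling may lose trans selectivity or go on to double coupling, and the borane may react sluggishly. Fallback: a Negishi alkylation with an organozinc reagent. From 19, hydroboration with 9-BBN and oxidation (NaOH, H2O2) give the homoallylic alcohol F5. I2, PPh3 and imidazole give the iodide F6, and Zn with LiCl gives the alkylzinc iodide F7. This is coupled with 16 using PdCl2(DPEphos), and the route is rejoined at 21.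

**Step 15.** The hindered tertiary sulfamate ester may ionise. Elimination toward C5 or a methyl shift from C9 would then compete. Fallback: a Chugaev elimination, which is concerted and cannot ionise. From 29, KH, CS2 and MeI give the S-methyl xanthate F8. Heating in o-xylene at 140 °C should expel carbonyl sulfide and methanethiol by syn elimination toward C1 only, and the route is rejoined at 30.

## Further compounds

F1 | step 13 | methyl (1S,2E,5R,6Z)-6-{(3E)-5-[(tert-butyldimethylsilyl)oxy]-3-methylpent-3-en-1-yl}-1,5-dimethyl-7-[(trimethylsilyl)oxy]cyclodeca-2,6-diene-1-carboxylate | COC(=O)[C@@]1(C)CCC/C(O[Si](C)(C)C)=C(CC/C(C)=C/CO[Si](C)(C)C(C)(C)C)/[C@H](C)C/C=C/1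
F2 | step 13 | lithium (1S,2E,5R,6Z)-6-{(3E)-5-[(tert-butyldimethylsilyl)oxy]-3-methylpent-3-en-1-yl}-1-(methoxycarbonyl)-1,5-dimethylcyclodeca-2,6-dien-7-olate | COC(=O)[C@@]1(C)CCC/C([O-])=C(CC/C(C)=C/CO[Si](C)(C)C(C)(C)C)/[C@H](C)C/C=C/1.[Li+]
F3 | step 2 | trimethyl{[(3R)-3-methyl-3-(2-methylprop-1-en-1-yl)cyclohex-1-en-1-yl]oxy}silane | CC(C)=C[C@@]1(C)CCCC(O[Si](C)(C)C)=C1
F4 | step 2 | (2S,3R)-2-(2-bromo-1-ethoxyethyl)-3-methyl-3-(2-methylprop-1-en-1-yl)cyclohexan-1-one | CC(C)=C[C@@]1(C)CCCC(=O)[C@@H]1C(OCC)CBr
F5 | step 11 | (3E)-5-[(tert-butyldimethylsilyl)oxy]-3-methylpent-3-en-1-ol | OCC/C(C)=C/CO[Si](C)(C)C(C)(C)C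
F6 | step 11 | tert-butyl{[(2E)-5-iodo-3-methylpent-2-en-1-yl]oxy}dimethylsilane | ICC/C(C)=C/CO[Si](C)(C)C(C)(C)C
F7 | step 11 | {(3E)-5-[(tert-butyldimethylsilyl)oxy]-3-methylpent-3-en-1-yl}(iodo)zinc | I[Zn]CC/C(C)=C/CO[Si](C)(C)C(C)(C)C
F8 | step 15 | methyl (1S,4aS,5S,6R,8aR)-5-{(3E)-5-[(tert-butyldimethylsilyl)oxy]-3-methylpent-3-en-1-yl}-1,5,6-trimethyl-4a-{[(methylsulfanyl)carbonothioyl]oxy}decahydronaphthalene-1-carboxylate | COC(=O)[C@@]1(C)CCC[C@]2(OC(=S)SC)[C@@H]1CC[C@@H](C)[C@]2(C)CC/C(C)=C/CO[Si](C)(C)C(C)(C)C
A1 | alternative 1 | 5-(but-3-yn-1-yl)-1,5,6-trimethyl-1,2,4a,5,6,7,8,8a-octahydronaphthalene-1-carboxylic acid | OC(=O)[C@@]1(C)CC=C[C@H]2[C@@H]1CC[C@@H](C)[C@]2(C)CCC#C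
A2 | alternative 2 | methacrolein (2-methylprop-2-enal) | CC(=C)C=O
A3 | alternative 2 | 5-(but-3-yn-1-yl)-1,5,6-trimethyl-1,2,3,5,6,7,8,8a-octahydronaphthalene-1-carbaldehyde | O=C[C@@]1(C)CCC=C2[C@@H]1CC[C@@H](C)[C@]2(C)CCC#C
A4 | alternative 3 | methyl 5-ethenyl-1,5,6-trimethyl-1,2,3,5,6,7,8,8a-octahydronaphthalene-1-carboxylate | COC(=O)[C@@]1(C)CCC=C2[C@@H]1CC[C@@H](C)[C@]2(C)C=C
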